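## Retrosynthetic overview

1. Broussonol A ⇒ tris-MOM flavonol, with acetal cleavage as the last step ⇒ flavone. The C3–O bond comes from C3-lithiation, borylation and peroxide oxidation, an oxidation that leaves both alkenes alone.
2. Flavone ⇒ flavanone ⇒ 2'-hydroxychalcone. Ring C closes by oxa-Michael addition of the only free phenol and is then dehydrogenated.
3. Chalcone ⇒ key C–C bond: intermolecular Claisen–Schmidt aldol condensation of an A-ring methyl ketone with a B-ring chromene aldehyde.
4. The ketone comes from phloroacetophenone through a 4-O-prenyl ether and an aromatic Claisen rearrangement, which gives the 1,1-dimethylallyl group. The aldehyde comes from protocatechualdehyde through a 4-O-(1,1-dimethylpropargyl) ether and a thermal chromene cascade.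
5. Ring order: both benzene rings are bought, the 2H-pyran (chromene) ring is made first, and the 4-pyranone ring C is made last.

Assumption: the target SMILES has no stereocentre and no stereogenic acyclic double bond. The "single enantiomer" is therefore the achiral compound itself. The transient racemic centres in 5, 12, 16 and 18 are all erased later.

## Route

**Step 1**
Reactants: 1 2,4,6-trihydroxyacetophenone (dried azeotropically); 2 3-methylbut-2-en-1-ol (prenol)
Product: 3 1-[2,6-dihydroxy-4-(3-methylbut-2-enyloxy)phenyl]ethanone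
Conditions: PPh3 (1.1 equiv), DIAD (1.1 equiv), THF, 0 °C → rt, 12 h
Reagents that add atoms: none
Why: Mitsunobu etherification, in which the non-chelated and most acidic 4-OH attacks the prenyloxyphosphonium ion at oxygen, so the C-prenylation seen with prenyl bromide and base is avoided.

**Step 2**
Reactants: 3 1-[2,6-dihydroxy-4-(3-methylbut-2-enyloxy)phenyl]ethanone
Product: 4 1-[2-hydroxy-6-(methoxymethoxy)-4-(3-methylbut-2-enyloxy)phenyl]ethanone
Conditions: MOMCl (1.1 equiv), i-Pr2NEt (1.5 equiv), CH2Cl2, 0 °C → rt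
Reagents that add atoms: chloromethyl methyl ether (MOMCl), COCCl
Why: O-alkylation (MOM protection) of two equivalent OH groups, which stops at the mono-ether because the remaining OH is locked in a hydrogen bond to the ketone.

**Step 3**
Reactants: 4 1-[2-hydroxy-6-(methoxymethoxy)-4-(3-methylbut-2-enyloxy)phenyl]ethanone
Product: 6 1-[2,4-dihydroxy-6-(methoxymethoxy)-3-(2-methylbut-3-en-2-yl)phenyl]ethanone, via ortho-dienone 5 (not isolated)
Conditions: PhNEt2, 190 °C, Ar, sealed tube, 2–3 h (stopped at full conversion)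
Reagents that add atoms: none
Why: Aromatic Claisen rearrangement ([3,3] with allyl inversion) turns O-prenyl into C-(1,1-dimethylallyl), and C3 is favoured because the chelated 2-OH raises C3–C4 double-bond character while the 6-OMOM chain shields C5; the centre of 5 is lost on tautomerisation.

**Step 4**
Reactants: 6 1-[2,4-dihydroxy-6-(methoxymethoxy)-3-(2-methylbut-3-en-2-yl)phenyl]ethanone
Product: 7 1-[2-hydroxy-4,6-bis(methoxymethoxy)-3-(2-methylbut-3-en-2-yl)phenyl]ethanone
Conditions: MOMCl (1.3 equiv), i-Pr2NEt (2 equiv), CH2Cl2, 0 °C → rt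
Reagents that add atoms: chloromethyl methyl ether (MOMCl), COCCl
Why: MOM protection of the free 4-OH, while the 2-OH is chelated and flanked by the tert-alkyl group and so stays free to become the ring oxygen.

**Step 5**
Reactants: 8 3,4-dihydroxybenzaldehyde; 9 3-chloro-3-methylbut-1-yne
Product: 10 3-hydroxy-4-[(2-methylbut-3-yn-2-yl)oxy]benzaldehyde
Conditions: DBU (1.2 equiv), CuCl2·2H2O (1 mol %), MeCN, 0 °C → rt, N2
Reagents that add atoms: none
Why: Copper-catalysed propargylic etherification, in which about one equivalent of base ionises only the 4-OH (para to CHO, pKa about 7) and that phenoxide captures the copper allenylidene.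

**Step 6**
Reactants: 10 3-hydroxy-4-[(2-methylbut-3-yn-2-yl)oxy]benzaldehyde
Product: 11 3-(methoxymethoxy)-4-[(2-methylbut-3-yn-2-yl)oxy]benzaldehyde
Conditions: MOMCl (1.3 equiv), i-Pr2NEt (2 equiv), CH2Cl2, 0 °C → rt
Reagents that add atoms: chloromethyl methyl ether (MOMCl), COCCl
Why: MOM protection of the only remaining phenol, to which the aldehyde and the alkyne are inert.

**Step 7**
Reactants: 11 3-(methoxymethoxy)-4-[(2-methylbut-3-yn-2-yl)oxy]benzaldehyde
Product: 15 8-(methoxymethoxy)-2,2-dimethyl-2H-chromene-6-carbaldehyde, via allenyl dienone 12 (not isolated), via allenylphenol 13 (not isolated), via ortho-quinone methide 14 (not isolated)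
Conditions: PhNEt2, 190–200 °C, Ar, 3 h
Reagents that add atoms: none
Why: Propargyl Claisen rearrangement, tautomerisation, 1,5-H shift and oxa-6π electrocyclisation in one cascade, where C3 is blocked by OMOM so only C5 can be attacked.

**Step 8 (key step)**
Reactants: 7 1-[2-hydroxy-4,6-bis(methoxymethoxy)-3-(2-methylbut-3-en-2-yl)phenyl]ethanone; 15 8-(methoxymethoxy)-2,2-dimethyl-2H-chromene-6-carbaldehyde
Product: 17 (E)-1-[2-hydroxy-4,6-bis(methoxymethoxy)-3-(2-methylbut-3-en-2-yl)phenyl]-3-[8-(methoxymethoxy)-2,2-dimethyl-2H-chromen-6-yl]prop-2-en-1-one, via aldol adduct 16 (not isolated)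
Conditions: KOH (50 % aq, excess), EtOH, rt, 36–48 h, Ar; cold dilute acid to pH 6
Reagents that add atoms: none
Why: Claisen–Schmidt crossed aldol condensation between the only enolisable partner (the methyl ketone) and a non-enolisable aldehyde, with E1cB dehydration erasing the carbinol centre of 16 and giving the E-enone; MOM ethers and alkenes are inert to KOH.

**Step 9**
Reactants: 17 the (E)-chalcone
Product: 18 rac-5,7-bis(methoxymethoxy)-2-[8-(methoxymethoxy)-2,2-dimethyl-2H-chromen-6-yl]-8-(2-methylbut-3-en-2-yl)chroman-4-one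
Conditions: NaOAc (5 equiv), EtOH, reflux, 24–36 h (recovered 17 recycled)
Reagents that add atoms: none
Why: Intramolecular oxa-Michael addition (chalcone–flavanone isomerisation), where only the 2'-OH is free so only the 8-substituted isomer can form, the 6'-alkoxy group shifts the equilibrium to the flavanone, and C2 forms racemic and is erased in step 10.

**Step 10**
Reactants: 18 the racemic flavanone
Product: 19 5,7-bis(methoxymethoxy)-2-[8-(methoxymethoxy)-2,2-dimethyl-2H-chromen-6-yl]-8-(2-methylbut-3-en-2-yl)-4H-chromen-4-one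
Conditions: DDQ (1.5–2 equiv), dry 1,4-dioxane, reflux, 8–12 h
Reagents that add atoms: none
Why: DDQ dehydrogenation by hydride abstraction from C2–H (benzylic, next to oxygen, stabilised by the para-alkoxy aryl group), with no side reaction expected because both side-chain alkenes lack allylic hydrogens and no free phenol is present.

**Step 11**
Reactants: 19 the flavone
Product: 22 3-hydroxy-5,7-bis(methoxymethoxy)-2-[8-(methoxymethoxy)-2,2-dimethyl-2H-chromen-6-yl]-8-(2-methylbut-3-en-2-yl)-4H-chromen-4-one, via 3-lithioflavone 20 (not isolated), via flavon-3-ylboronate 21 (not isolated)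
Conditions: LDA (commercial solution, 1.5 equiv), THF, −78 °C, 45 min; B(OMe)3 (3 equiv), −78 → 0 °C; AcOH (2 equiv), 30 % H2O2, 0 °C → rt, 1 h
Reagents that add atoms: hydrogen peroxide, OO (the C3 oxygen of 22); in the intermediates only: lithium diisopropylamide, CC(C)[N-]C(C)C.[Li+] (Li of 20), and trimethyl borate, COB(OC)OC (B(OMe)2 of 21)
Why: Carbonyl-directed C3-lithiation of the flavone, borylation and boronate oxidation (1,2-migration from B to O), using H2O2, which does not epoxidise unactivated alkenes as dioxiranes or peracids would.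

**Step 12**
Reactants: 22 the tris-MOM flavonol
Product: 23 Broussonol A, 3,5,7-trihydroxy-2-(8-hydroxy-2,2-dimethyl-2H-chromen-6-yl)-8-(2-methylbut-3-en-2-yl)-4H-chromen-4-one
Conditions: conc. HCl (cat.), MeOH–THF, 45 °C, 2 h
Reagents that add atoms: none
Why: Acid-catalysed acetal exchange (MOM cleavage) under mild conditions, which the monosubstituted vinyl group (it would give only a secondary cation) and the 2,2-dimethylchromene tolerate.

## Compound list

1 | 2,4,6-trihydroxyacetophenone | CC(=O)c1c(O)cc(O)cc1O | starting material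
2 | 3-methylbut-2-en-1-ol (prenol) | CC(C)=CCO | starting material
3 | 1-[2,6-dihydroxy-4-(3-methylbut-2-enyloxy)phenyl]ethanone | CC(=O)c1c(O)cc(OCC=C(C)C)cc1O | intermediate
4 | 1-[2-hydroxy-6-(methoxymethoxy)-4-(3-methylbut-2-enyloxy)phenyl]ethanone | CC(=O)c1c(O)cc(OCC=C(C)C)cc1OCOC | intermediate
5 | rac-4-acetyl-5-hydroxy-3-(methoxymethoxy)-6-(2-methylbut-3-en-2-yl)cyclohexa-2,4-dien-1-one (ortho-dienone; not isolated) | CC(=O)C1=C(O)C(C(C)(C)C=C)C(=O)C=C1OCOC | intermediate
6 | 1-[2,4-dihydroxy-6-(methoxymethoxy)-3-(2-methylbut-3-en-2-yl)phenyl]ethanone | CC(=O)c1c(O)c(C(C)(C)C=C)c(O)cc1OCOC | intermediate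
7 | 1-[2-hydroxy-4,6-bis(methoxymethoxy)-3-(2-methylbut-3-en-2-yl)phenyl]ethanone | CC(=O)c1c(O)c(C(C)(C)C=C)c(OCOC)cc1OCOC | intermediate
8 | 3,4-dihydroxybenzaldehyde | O=Cc1ccc(O)c(O)c1 | starting material
9 | 3-chloro-3-methylbut-1-yne | C#CC(C)(C)Cl | starting material
10 | 3-hydroxy-4-[(2-methylbut-3-yn-2-yl)oxy]benzaldehyde | O=Cc1ccc(OC(C)(C)C#C)c(O)c1 | intermediate
11 | 3-(methoxymethoxy)-4-[(2-methylbut-3-yn-2-yl)oxy]benzaldehyde | O=Cc1ccc(OC(C)(C)C#C)c(OCOC)c1 | intermediate
12 | rac-5-(methoxymethoxy)-3-(3-methylbuta-1,2-dien-1-yl)-4-oxocyclohexa-1,5-diene-1-carbaldehyde (allenyl dienone; not isolated) | O=CC1=CC(C=C=C(C)C)C(=O)C(OCOC)=C1 | intermediate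
13 | 4-hydroxy-3-(methoxymethoxy)-5-(3-methylbuta-1,2-dien-1-yl)benzaldehyde (allenylphenol; not isolated) | O=Cc1cc(C=C=C(C)C)c(O)c(OCOC)c1 | intermediate
14 | 5-(methoxymethoxy)-3-(3-methylbut-2-enylidene)-4-oxocyclohexa-1,5-diene-1-carbaldehyde, side chain syn to C=O (ortho-quinone methide; not isolated) | O=CC1=C/C(=C/C=C(C)C)C(=O)C(OCOC)=C1 | intermediate
15 | 8-(methoxymethoxy)-2,2-dimethyl-2H-chromene-6-carbaldehyde | O=Cc1cc(OCOC)c2c(c1)C=CC(C)(C)O2 | intermediate
16 | rac-3-hydroxy-1-[2-hydroxy-4,6-bis(methoxymethoxy)-3-(2-methylbut-3-en-2-yl)phenyl]-3-[8-(methoxymethoxy)-2,2-dimethyl-2H-chromen-6-yl]propan-1-one (aldol adduct; not isolated) | O=C(CC(O)c1cc(OCOC)c2c(c1)C=CC(C)(C)O2)c1c(O)c(C(C)(C)C=C)c(OCOC)cc1OCOC | intermediate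
17 | (E)-1-[2-hydroxy-4,6-bis(methoxymethoxy)-3-(2-methylbut-3-en-2-yl)phenyl]-3-[8-(methoxymethoxy)-2,2-dimethyl-2H-chromen-6-yl]prop-2-en-1-one | O=C(/C=C/c1cc(OCOC)c2c(c1)C=CC(C)(C)O2)c1c(O)c(C(C)(C)C=C)c(OCOC)cc1OCOC | intermediate
18 | rac-5,7-bis(methoxymethoxy)-2-[8-(methoxymethoxy)-2,2-dimethyl-2H-chromen-6-yl]-8-(2-methylbut-3-en-2-yl)chroman-4-one | O=C1CC(c2cc(OCOC)c3c(c2)C=CC(C)(C)O3)Oc2c1c(OCOC)cc(OCOC)c2C(C)(C)C=C | intermediate
19 | 5,7-bis(methoxymethoxy)-2-[8-(methoxymethoxy)-2,2-dimethyl-2H-chromen-6-yl]-8-(2-methylbut-3-en-2-yl)-4H-chromen-4-one | O=c1cc(-c2cc(OCOC)c3c(c2)C=CC(C)(C)O3)oc2c1c(OCOC)cc(OCOC)c2C(C)(C)C=C | intermediate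
20 | 3-lithio derivative of 19 (not isolated) | [Li]c1c(-c2cc(OCOC)c3c(c2)C=CC(C)(C)O3)oc2c(C(C)(C)C=C)c(OCOC)cc(OCOC)c2c1=O | intermediate
21 | dimethyl boronate of 19 at C3 (not isolated) | COB(OC)c1c(-c2cc(OCOC)c3c(c2)C=CC(C)(C)O3)oc2c(C(C)(C)C=C)c(OCOC)cc(OCOC)c2c1=O | intermediate
22 | 3-hydroxy-5,7-bis(methoxymethoxy)-2-[8-(methoxymethoxy)-2,2-dimethyl-2H-chromen-6-yl]-8-(2-methylbut-3-en-2-yl)-4H-chromen-4-one | O=c1c(O)c(-c2cc(OCOC)c3c(c2)C=CC(C)(C)O3)oc2c1c(OCOC)cc(OCOC)c2C(C)(C)C=C | intermediate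
23 | Broussonol A (achiral) | C=CC(C)(C)c1c(O)cc(O)c2c(=O)c(O)c(-c3cc(O)c4c(c3)C=CC(C)(C)O4)oc12 | target

## Step count

Total steps: 12. Longest linear sequence: 9 (steps 1–4 and 8–12). The aldehyde branch (steps 5–7) is convergent.

## Steps most likely to fail

**Step 1 (selective 4-O-prenylation of a triol).**
- Risk: some etherification of a chelated OH, bis-ether formation, or traces of C-alkylation could lower the yield.
- Fallback: it sets out from 1 and comes back at 4, and it differentiates the oxygens by protecting groups before any prenyl electrophile is used.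
- Compound 1 is mono-silylated at the free 4-OH (TBSCl 1.0 equiv, imidazole, DMF, 0 °C) to 1-[4-(tert-butyldimethylsilyloxy)-2,6-dihydroxyphenyl]ethanone F1.
- One of the two equivalent chelated OH groups is then protected (MOMCl, i-Pr2NEt) to give 1-[4-(tert-butyldimethylsilyloxy)-2-hydroxy-6-(methoxymethoxy)phenyl]ethanone F2.
- TBAF/AcOH in THF at 0 °C frees 1-[2,4-dihydroxy-6-(methoxymethoxy)phenyl]ethanone F3.
- Plain Williamson alkylation of the non-chelated 4-OH (prenyl bromide, K2CO3, acetone, reflux) gives 4.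

**Step 3 (aromatic Claisen rearrangement).**
- Risk: partial attack at C5, or onward reactions of the o-(1,1-dimethylallyl)phenol such as the abnormal Claisen rearrangement or dihydrofuran formation.
- Fallback: it sets out from 3 and comes back at 7, and it moves the regiochemical decision out of the pericyclic step.
- The symmetrical diol 3, whose two ortho positions are identical, is rearranged in PhNEt2 to 1-[2,4,6-trihydroxy-3-(2-methylbut-3-en-2-yl)phenyl]ethanone F4.
- A sterically controlled double protection (MOMCl 2.2 equiv, i-Pr2NEt, 0 °C) takes the 4-OH and the unhindered 6-OH. The 2-OH, wedged between the acetyl and the tert-alkyl group, stays free, and the product is 7.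

**Step 11 (C3 hydroxylation through the lithioflavone).**
- Risk: self-addition of the vinyl-lithium to unreacted flavone, or incomplete metalation.
- Fallback: it sets out from 17 and comes back at 22, bypassing 18 and 19 by an Algar–Flynn–Oyamada reaction (30 % H2O2, aq NaOH, MeOH–THF, 0 °C → rt).
- Nucleophilic epoxidation of the enone and opening at the benzylic carbon by the 2'-phenoxide give rac-trans-3-hydroxy-5,7-bis(methoxymethoxy)-2-[8-(methoxymethoxy)-2,2-dimethyl-2H-chromen-6-yl]-8-(2-methylbut-3-en-2-yl)chroman-4-one F5, which is oxidised in the same pot to 22.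
- The para-alkoxy B ring favours this mode of opening. The aurone by-product expected from the 6'-alkoxy group is removed by chromatography.

## Further compounds

F1 | step 1 | 1-[4-(tert-butyldimethylsilyloxy)-2,6-dihydroxyphenyl]ethanone | CC(=O)c1c(O)cc(O[Si](C)(C)C(C)(C)C)cc1O
F2 | step 1 | 1-[4-(tert-butyldimethylsilyloxy)-2-hydroxy-6-(methoxymethoxy)phenyl]ethanone | CC(=O)c1c(O)cc(O[Si](C)(C)C(C)(C)C)cc1OCOC
F3 | step 1 | 1-[2,4-dihydroxy-6-(methoxymethoxy)phenyl]ethanone | CC(=O)c1c(O)cc(O)cc1OCOC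
F4 | step 3 | 1-[2,4,6-trihydroxy-3-(2-methylbut-3-en-2-yl)phenyl]ethanone | CC(=O)c1c(O)cc(O)c(C(C)(C)C=C)c1O
F5 | step 11 | rac-trans-3-hydroxy-5,7-bis(methoxymethoxy)-2-[8-(methoxymethoxy)-2,2-dimethyl-2H-chromen-6-yl]-8-(2-methylbut-3-en-2-yl)chroman-4-one (2R,3R enantiomer drawn) | COCOc1cc(cc2C=CC(C)(C)Oc12)[C@@H]1[C@H](C(=O)c2c(O1)c(C(C)(C)C=C)c(OCOC)cc2OCOC)O
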